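(All runs were generated by integration with constants of no real substance; scatter was added.)

11.8 turnovers fit into the asked time. That is the turnover count, the asked time divided by the lifetime of the unread part. The unread part is whatever of the charge shows neither as Z nor as X.

| flask | Q | D | remark | time |
|---|---|---|---|---|
| green | 1.5 M | 200 mM (held) | the very flask that is asked about, followed so far |  |
| violet | 3 M | 200 mM (held) | run made earlier |  |
| flask | 1.5 M | 200 mM (held) |  | 2.5 min |

| run | time / s | Z / % | X / % |
|---|---|---|---|
| green | 12.0 | 36.7 | 19.0 |
| green | 25.0 | 45.4 | 38.7 |
| green | 30.0 | 48.2 | 42.8 |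
| green | 50.0 | 50.1 | 47.5 |
| violet | 25.0 | 45.3 | 37.2 |
| violet | 50.0 | 49.0 | 47.5 |
| violet | 80.0 | 49.1 | 48.0 |
| violet | 120 | 49.9 | 49.4 |

(scatter of a reading: 1 percentage point)

- the state of affairs at 2.5 min: stopped, and by what, or still going (all of Q has reacted / forward and back rates have come level / it is still moving)
- amount of Z at 2.5 min, in percent of the Q charged
- amount of X at 2.5 min, in percent of the Q charged
- amount of E at 2.5 min, in percent of the Q charged

- the earlier runs were read with a standard deviation of 1 percentage point
- at the start none of D is in solution
- the reaction counts as stopped when no species that holds the Q changes by six tenths of a point or more over the second half of the time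

Follow the green flask, which is the flask asked about.

1. First instants. At 12.0 s the unread part is 44.3%. Z, at 36.7%, is higher than X, at 19.0%.

2. Middle. At 25.0 s the unread part is 15.9%. That fall gives a rate of 0.0788 s⁻¹, so the lifetime, the usual time constant, is 12.7 s. The violet run has twice the Q, yet at 25.0 s it reads Z 45.3% against 45.4% in the green run. So you may take one lifetime for both.

3. End. Reckoned at that lifetime from the value at 25.0 s, the part of the unread share of the green flask that still fades comes to 0.309% at half the asked time, so what can still change over the second half is less than the stopping margin. At the asked time the same reckoning gives <0.001%. D is held, and with so little fading I take Q as the limiting reagent and call the green flask stopped by Q.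

4. Residue. Using the one lifetime, I reckon the fading part at 80.0 s in the violet run as 0.208%. The last two violet readings leave a mean gap of 1.80%, which is more, with a scatter near 1 percentage point. I read that lasting gap as E. The same violet readings give Z 49.5% and X 48.7%, and I carry these readings over to the green flask as my reckoning.

The forecast says all of Q has reacted, with Z 50%, X 49.7% and E 0.3%, since the “reaction has stopped because Q is consumed”; its E is lower than my 1.80%.

The flask gives all of Q has reacted, with Z 49.7%, X 48.7% and E 1.62%.

    Q ⇌ G (K = 0.520, k = 0.140 s⁻¹)
    J + G → Z (k = 2.40 M⁻¹ s⁻¹)
    G → E (k = 0.00770 s⁻¹)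
    D ⇌ J, rate k4*(csat - [J]) (kL = 12.0 s⁻¹)
    Z ⇌ X (K = 0.980, k = 0.110 s⁻¹)

In the green flask, Q stood at 0.173% at 1.25 min, half the asked time. Left until 4.0 min, the same flask counts 18.9 turnovers against 11.8, and its E stands at 1.62%, with Q at 0%.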